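**Plan**

1. Retrosynthetic cuts, in order: the aryl ketone C(=O)–aryl bond and the silyl ethers; the O–CH(aryl) bond of the tetrahydrofuran ring that carries the keto-chain arene; in the other tetrahydrofuran ring, the C–C bond between the ArCH carbon and the ring-fusion carbon (forward: contraction of a seven-membered ring); the dioxepine–alkenyl C–C bond; the C2–C3 bond of the dihydrobenzofuran.
2. Enabling feature: that ring contains ArCH–O–CH2, and its ArCH carbon sits next to a ring carbon carrying an exocyclic CH2–O carbon. With that carbon as CHO, the ring is a 2-aryltetrahydrofuran-3-carbaldehyde, the 1,3 O-to-C isomer of a 2-aryl-4,5-dihydro-1,3-dioxepine (a cyclic vinyl acetal holding the same ArCH, O, CH2 and CH atoms plus the two enol carbons).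
3. Forward order: dihydrobenzofuran by carbene C–H insertion on an arene whose aldehyde is already masked as the 4,7-dihydro-1,3-dioxepine; side-chain arene by auxiliary hydroxymethylation; Heck union (allyl acetal to vinyl acetal); ring contraction to the first tetrahydrofuran; second tetrahydrofuran by benzylic etherification; ketone from the Weinreb amide; desilylation.
4. Stereochemistry: the cis C2/C3 pair of the dihydrobenzofuran from Rh2(R-PTTL)4; the side-chain centre from an oxazolidinone; dioxepine C5 from the Heck reaction with Pd2(dba)3 and an (R)-phosphinooxazoline ligand, relayed in the ring contraction to the two new ring carbons; the formyl-bearing carbon then inverted by lactol-trapped epimerisation; the last benzylic centre by exo closure of a benzylic cation.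

Key step: step 19

**Assumptions**

- The dihydrobenzofuran of the target is 2,3-cis (2S,3S) as written, so a cis-selective ring construction is used and strong acid is avoided afterwards.
- The sense of induction of Rh2(R-PTTL)4 (step 5) and of the (R)-phosphinooxazoline ligand (step 18) is assigned by analogy; if either proves opposite, the mirror-image catalyst is used.
- Compounds 1 and 39 are taken as catalogue items (otherwise one silylation each from vanillin and from 12).

**Abbreviations**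

- TBS = tert-butyldimethylsilyl.
- DBF = (2S,3S)-3-[(TBS-oxy)methyl]-2-[4-(TBS-oxy)-3-methoxyphenyl]-7-methoxy-2,3-dihydro-1-benzofuran-5-yl.
- ArW = 4-(TBS-oxy)-3-methoxy-5-[(2S)-1-(TBS-oxy)-3-[methoxy(methyl)amino]-3-oxopropan-2-yl]phenyl.

**Fragment A (steps 1–7)**

Step 1
Reactants: 1 4-(TBS-oxy)-3-methoxybenzaldehyde
Product: 2 [4-(TBS-oxy)-3-methoxyphenyl]methanol
Conditions: NaBH4, EtOH/THF, 0 °C
Reagents that add atoms: none
Why: Borohydride reduction of the aldehyde; the aryl silyl ether should survive at 0 °C.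

Step 2
Reactants: 2 [4-(TBS-oxy)-3-methoxyphenyl]methanol; 3 4-hydroxy-3-iodo-5-methoxybenzaldehyde (5-iodovanillin)
Product: 4 4-{[4-(TBS-oxy)-3-methoxyphenyl]methoxy}-3-iodo-5-methoxybenzaldehyde
Conditions: PPh3, DIAD, THF, 0 °C to rt
Reagents that add atoms: none
Why: Mitsunobu etherification; the formyl-acidified phenol should be alkylated by the primary benzylic alkoxyphosphonium salt under neutral conditions.

Step 3
Reactants: 4 the aryl benzyl ether aldehyde; 5 (Z)-but-2-ene-1,4-diol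
Product: 6 2-(4-{[4-(TBS-oxy)-3-methoxyphenyl]methoxy}-3-iodo-5-methoxyphenyl)-4,7-dihydro-1,3-dioxepine
Conditions: PPTS (cat.), benzene, reflux, Dean–Stark
Reagents that add atoms: none
Why: Acid-catalysed acetalisation with azeotropic removal of water; the seven-membered allyl acetal masks the aldehyde through the carbene steps and is the later Heck partner.

Step 4
Reactants: 6 the iodoarene acetal; 7 ethyl diazoacetate
Product: 8 ethyl 2-diazo-2-[2-{[4-(TBS-oxy)-3-methoxyphenyl]methoxy}-5-(4,7-dihydro-1,3-dioxepin-2-yl)-3-methoxyphenyl]acetate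
Conditions: Pd(PPh3)4 (5 mol%), Ag2CO3, Et3N, toluene, rt
Reagents that add atoms: none
Why: Palladium-catalysed cross-coupling of an aryl iodide with an acceptor diazo compound with retention of the diazo group (C–H arylation of the diazoacetate); the ring alkene and the acetal should be inert at rt.

Step 5
Reactants: 8 the aryldiazoacetate
Product: 9 ethyl (2S,3R)-2-[4-(TBS-oxy)-3-methoxyphenyl]-5-(4,7-dihydro-1,3-dioxepin-2-yl)-7-methoxy-2,3-dihydro-1-benzofuran-3-carboxylate (2,3-cis)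
Conditions: Rh2(R-PTTL)4 (1 mol%), toluene, −60 °C
Reagents that add atoms: none
Why: Intramolecular 1,5 C–H insertion of the dirhodium carbenoid into the benzylic, ether-activated C–H bond (Hashimoto-type dihydrobenzofuran synthesis); the concerted insertion should give the cis isomer and the chiral carboxylate ligands should set both new centres.

Step 6
Reactants: 9 the cis ester
Product: 10 [(2S,3S)-2-[4-(TBS-oxy)-3-methoxyphenyl]-5-(4,7-dihydro-1,3-dioxepin-2-yl)-7-methoxy-2,3-dihydro-1-benzofuran-3-yl]methanol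
Conditions: DIBAL-H, CH2Cl2, −78 °C; potassium sodium tartrate work-up
Reagents that add atoms: none
Why: Low-temperature hydride reduction of the ester to the primary alcohol without enolisation, so the cis relationship should be kept.

Step 7
Reactants: 10 the primary alcohol
Product: 11 2-(DBF)-4,7-dihydro-1,3-dioxepine (fragment A)
Conditions: TBSCl, imidazole, DMF, rt
Reagents that add atoms: tert-butyldimethylsilyl chloride CC(C)(C)[Si](C)(C)Cl
Why: Standard silylation of a primary alcohol.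

**Fragment B (steps 8–17)**

Step 8
Reactants: 12 4-bromo-2-methoxyphenol
Product: 13 4-bromo-2-iodo-6-methoxyphenol
Conditions: NIS, TsOH (cat.), MeCN, 0 °C to rt
Reagents that add atoms: N-iodosuccinimide O=C1CCC(=O)N1I
Why: Electrophilic iodination ortho to the hydroxyl group, the para position being blocked by bromine.

Step 9
Reactants: 13 4-bromo-2-iodo-6-methoxyphenol
Product: 14 (4-bromo-2-iodo-6-methoxyphenoxy)(tert-butyl)dimethylsilane
Conditions: TBSCl, imidazole, DMF, 40 °C
Reagents that add atoms: tert-butyldimethylsilyl chloride CC(C)(C)[Si](C)(C)Cl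
Why: Silylation of the hindered phenol; the flanked aryl silyl ether should be robust in the steps that follow.

Step 10
Reactants: 14 the silyl ether; 15 (2-tert-butoxy-2-oxoethyl)zinc bromide
Product: 16 tert-butyl 2-[5-bromo-2-(TBS-oxy)-3-methoxyphenyl]acetate
Conditions: Pd(dba)2 (2 mol%), Q-Phos (2 mol%), THF, rt
Reagents that add atoms: none
Why: Negishi-type coupling of a Reformatsky reagent (alpha-arylation of an ester zinc enolate); the C–I bond should react well before the C–Br bond with 1.1 equivalents of zinc reagent.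

Step 11
Reactants: 16 the tert-butyl ester
Product: 17 2-[5-bromo-2-(TBS-oxy)-3-methoxyphenyl]acetic acid
Conditions: TFA, CH2Cl2, 0 °C to rt
Reagents that add atoms: none
Why: Acidolysis of the tert-butyl ester with loss of isobutene; the aryl silyl ether should tolerate the short exposure.

Step 12
Reactants: 17 the arylacetic acid; 18 (R)-4-benzyl-1,3-oxazolidin-2-one
Product: 20 (R)-4-benzyl-3-{2-[5-bromo-2-(TBS-oxy)-3-methoxyphenyl]acetyl}-1,3-oxazolidin-2-one, via mixed pivalic anhydride 19 (not isolated)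
Conditions: PivCl, Et3N, THF, −20 °C; then 18, LiCl, rt
Reagents that add atoms: none
Why: Mixed-anhydride N-acylation of the oxazolidinone under the mild LiCl/Et3N protocol.

Step 13
Reactants: 20 the N-arylacetyl oxazolidinone
Product: 22 (R)-4-benzyl-3-{(2S)-2-[5-bromo-2-(TBS-oxy)-3-methoxyphenyl]-3-hydroxypropanoyl}-1,3-oxazolidin-2-one, via chlorotitanium enolate 21 (not isolated)
Conditions: TiCl4, i-Pr2NEt, CH2Cl2, 0 °C; then 1,3,5-trioxane, TiCl4, 0 °C
Reagents that add atoms: 1,3,5-trioxane C1OCOCO1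
Why: Evans hydroxymethylation of a titanium enolate; the chelated Z-enolate should be attacked by the formaldehyde equivalent on the face opposite the benzyl group, which gives the 2S centre.

Step 14
Reactants: 22 the hydroxymethyl imide
Product: 23 (2S)-2-[5-bromo-2-(TBS-oxy)-3-methoxyphenyl]-3-hydroxy-N-methoxy-N-methylpropanamide
Conditions: MeONHMe·HCl, Me3Al, CH2Cl2, −10 to 0 °C
Reagents that add atoms: N,O-dimethylhydroxylamine hydrochloride CNOC.Cl
Why: Weinreb transamidation of the imide by an aluminium amide, assisted by the free beta-hydroxyl, which should remove the auxiliary without enolising the benzylic centre.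

Step 15
Reactants: 23 the hydroxy Weinreb amide
Product: 24 (2S)-2-[5-bromo-2-(TBS-oxy)-3-methoxyphenyl]-3-(TBS-oxy)-N-methoxy-N-methylpropanamide
Conditions: TBSCl, imidazole, DMF, rt
Reagents that add atoms: tert-butyldimethylsilyl chloride CC(C)(C)[Si](C)(C)Cl
Why: Standard silylation of a primary alcohol.

Step 16
Reactants: 24 the bromoarene Weinreb amide; 25 tributyl(1-ethoxyvinyl)stannane
Product: 27 (2S)-2-[5-acetyl-2-(TBS-oxy)-3-methoxyphenyl]-3-(TBS-oxy)-N-methoxy-N-methylpropanamide, via enol ether 26 (not isolated)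
Conditions: PdCl2(PPh3)2 (5 mol%), toluene, 95 °C; then oxalic acid, wet THF, 0 °C
Reagents that add atoms: water O
Why: Stille coupling at the unhindered C–Br bond, then mild hydrolysis of the aryl enol ether to the methyl ketone under neutral to weakly acidic conditions that should leave the benzylic centre untouched.

Step 17
Reactants: 27 the methyl ketone
Product: 29 1-(ArW)ethenyl trifluoromethanesulfonate (fragment B), via potassium enolate 28 (not isolated)
Conditions: KHMDS (1.05 equiv), THF, −78 °C; then PhNTf2, −78 to −20 °C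
Reagents that add atoms: N-phenylbis(trifluoromethanesulfonimide) O=S(=O)(N(c1ccccc1)S(=O)(=O)C(F)(F)F)C(F)(F)F
Why: Kinetic deprotonation of the methyl ketone and O-triflation of the enolate; the tertiary benzylic hydrogen next to the amide is less acidic and far more hindered, so it should not be removed.

**Union and core (steps 18–25)**

Step 18
Reactants: 11 2-(DBF)-4,7-dihydro-1,3-dioxepine; 29 1-(ArW)ethenyl trifluoromethanesulfonate
Product: 30 (5S)-2-(DBF)-5-[1-(ArW)ethenyl]-4,5-dihydro-1,3-dioxepine (both epimers at the acetal carbon)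
Conditions: Pd2(dba)3 (3 mol%), (R)-4-tert-butyl-2-[2-(diphenylphosphino)phenyl]-4,5-dihydrooxazole (7 mol%), i-Pr2NEt, benzene, 60 °C
Reagents that add atoms: none
Why: Cationic asymmetric Heck reaction of an alkenyl triflate with a 4,7-dihydro-1,3-dioxepine; syn insertion followed by syn beta-hydride elimination towards O–CH2 should give the cyclic vinyl acetal directly, and the chiral P,N ligand should choose between the enantiotopic alkene carbons to set C5.

Step 19
Reactants: 30 (5S)-2-(DBF)-5-[1-(ArW)ethenyl]-4,5-dihydro-1,3-dioxepine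
Product: 32 (2S,3R,4S)-2-(DBF)-4-[1-(ArW)ethenyl]oxolane-3-carbaldehyde, via oxocarbenium–enolate ion pair 31 (not isolated)
Conditions: BF3·OEt2 (1.2 equiv), 2,6-di-tert-butyl-4-methylpyridine (0.2 equiv), CH2Cl2, −78 °C; Et3N quench at −78 °C
Reagents that add atoms: none
Why: BF3 binds the enol-ether oxygen O1 of the vinyl acetal and breaks the O1–C2 bond, giving a benzylic oxocarbenium ion (stabilised by the para oxygen of the dihydrobenzofuran) paired with a boron enolate; the enolate carbon C6 then bonds to C2, so the seven-membered ring O1–C2–O3–C4–C5–C6=C7 contracts to the tetrahydrofuran O3–C2–C6–C5–C4 and C7 is pushed out as the formyl group. This is the known Lewis-acid rearrangement of 4,5-dihydro-1,3-dioxepines to tetrahydrofuran-3-carbaldehydes, a Petasis–Ferrier-type 1,3 O-to-C shift. The ring closes in a 5-(enol-exo)-endo-trig mode, the enolate carbon attacking the oxocarbenium carbon whose C=O+ bond lies inside the new ring, a closure that is open to such a cationic acceptor. The Heck-derived centre (old C5, new C4) is untouched; the new C3 should form trans to the C4 substituent because the enolate reacts in the allylic-strain-minimised conformer (C5–H eclipsing the enol double bond, tether on the face away from the arylvinyl group); the new C2 is set by collapse of the tight ion pair at −78 °C, which for this rearrangement gives the 2,3-cis product under kinetic control, so the aryl group ends cis to formyl and trans to the C4 substituent. The step needs this facial selectivity at C2 (it fixes the absolute configuration of the aryl-bearing ring carbon, whereas C3 is inverted in step 21) and chemoselectivity for the enolate over Prins capture of the oxocarbenium by the 1,1-disubstituted styrene; low temperature and the higher nucleophilicity and proximity of the boron enolate should secure both, and the two acetal epimers converge because that carbon becomes planar.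

Step 20
Reactants: 32 the tetrahydrofuran aldehyde
Product: 33 (2S,3R,4R)-2-(DBF)-4-[1,2-dihydroxy-1-(ArW)ethyl]oxolane-3-carbaldehyde (both epimers at the tertiary carbinol)
Conditions: OsO4 (2 mol%), NMO, acetone/H2O, 0 °C to rt
Reagents that add atoms: N-methylmorpholine N-oxide C[N+]1([O-])CCOCC1; water O
Why: Upjohn dihydroxylation of the only alkene; it puts in the oxygen of the future benzylic C–O bond and provides a hydroxyl group that can trap the aldehyde in the next step.

Step 21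
Reactants: 33 the dihydroxy aldehyde
Product: 35 (2S,3R,4R)-2-(DBF)-4-[1,2-dihydroxy-1-(ArW)ethyl]-3-(hydroxymethyl)oxolane, via bicyclic lactol 34 (not isolated)
Conditions: DBU (0.3 equiv), THF, rt; then NaBH4, EtOH, 0 °C
Reagents that add atoms: none
Why: Base epimerisation of the aldehyde alpha-carbon C3 through its enolate, drawn towards the 3,4-cis isomer because only that isomer can close the five-membered cis-fused lactol with the tertiary hydroxyl (the 3,7-dioxabicyclo[3.3.0]octane skeleton of the target) and because it also relieves the cis aryl/formyl interaction, then borohydride reduction of the lactol through its open form, so that C3 should end trans to the aryl group and cis to the C4 branch as in the target.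

Step 22
Reactants: 35 the triol
Product: 37 (2S,3R,4R)-2-(DBF)-4-[hydroxy(ArW)methyl]-3-(hydroxymethyl)oxolane (both carbinol epimers), via hydroxy ketone 36 (not isolated)
Conditions: NaIO4, THF/pH 7 buffer, 0 °C; extractive work-up; then NaBH4, EtOH, 0 °C
Reagents that add atoms: none
Why: Periodate cleavage of the tertiary/primary 1,2-diol unveils the aryl ketone, which is reduced at once so that the carbon alpha to it (C4) has no time to epimerise; the carbinol configuration does not matter for the next step.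

Step 23
Reactants: 37 the diol
Product: 38 (1S,3aR,4S,6aR)-1-(ArW)-4-(DBF)tetrahydro-1H,3H-furo[3,4-c]furan
Conditions: CSA (10 mol%), 4 Å molecular sieves, CH2Cl2, 0 °C
Reagents that add atoms: none
Why: Acid-catalysed SN1 etherification; the para-silyloxybenzylic cation should be captured 5-exo-trig by the primary hydroxyl with the aryl group on the convex (exo) face, and the weak acid at 0 °C should leave the cis-dihydrobenzofuran intact.

Step 24
Reactants: 38 the furofuran Weinreb amide; 39 (4-bromo-2-methoxyphenoxy)(tert-butyl)dimethylsilane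
Product: 41 the pentakis-TBS ether of the target (aryl ketone), via aryllithium 40 (not isolated)
Conditions: 39 (3 equiv), n-BuLi, THF, −78 °C; then 38, −78 to −50 °C; NH4Cl quench at −78 °C
Reagents that add atoms: none
Why: Weinreb ketone synthesis; the aryllithium adds once to give a chelated tetrahedral intermediate that releases the ketone only on the cold quench, so the base-sensitive alpha-aryl ketone should never meet the organolithium.

Step 25
Reactants: 41 the pentakis-TBS ether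
Product: 42 CNP0174045.1 (target)
Conditions: HF·pyridine, pyridine, THF, 0 °C to rt; pH 7 buffer work-up
Reagents that add atoms: none
Why: Global fluoride desilylation under buffered, weakly acidic conditions, which should avoid base (retro-aldol, epimerisation of the alpha-aryl ketone) and strong acid (benzofuran formation, epimerisation of the benzylic ethers).

**Compound list**

1 | 4-[(tert-butyldimethylsilyl)oxy]-3-methoxybenzaldehyde | COc1cc(C=O)ccc1O[Si](C)(C)C(C)(C)C | starting material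
2 | {4-[(tert-butyldimethylsilyl)oxy]-3-methoxyphenyl}methanol | COc1cc(CO)ccc1O[Si](C)(C)C(C)(C)C | intermediate
3 | 4-hydroxy-3-iodo-5-methoxybenzaldehyde | COc1cc(C=O)cc(I)c1O | starting material
4 | 4-{[4-(TBS-oxy)-3-methoxyphenyl]methoxy}-3-iodo-5-methoxybenzaldehyde | COc1cc(C=O)cc(I)c1OCc1ccc(O[Si](C)(C)C(C)(C)C)c(OC)c1 | intermediate
5 | (Z)-but-2-ene-1,4-diol | OC/C=C\CO | starting material
6 | 2-(4-{[4-(TBS-oxy)-3-methoxyphenyl]methoxy}-3-iodo-5-methoxyphenyl)-4,7-dihydro-1,3-dioxepine | COc1cc(C2OCC=CCO2)cc(I)c1OCc1ccc(O[Si](C)(C)C(C)(C)C)c(OC)c1 | intermediate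
7 | ethyl diazoacetate | CCOC(=O)C=[N+]=[N-] | starting material
8 | ethyl 2-diazo-2-[2-{[4-(TBS-oxy)-3-methoxyphenyl]methoxy}-5-(4,7-dihydro-1,3-dioxepin-2-yl)-3-methoxyphenyl]acetate | CCOC(=O)C(=[N+]=[N-])c1cc(C2OCC=CCO2)cc(OC)c1OCc1ccc(O[Si](C)(C)C(C)(C)C)c(OC)c1 | intermediate
9 | ethyl (2S,3R)-2-[4-(TBS-oxy)-3-methoxyphenyl]-5-(4,7-dihydro-1,3-dioxepin-2-yl)-7-methoxy-2,3-dihydro-1-benzofuran-3-carboxylate (cis) | CCOC(=O)[C@@H]1c2cc(C3OCC=CCO3)cc(OC)c2O[C@@H]1c1ccc(O[Si](C)(C)C(C)(C)C)c(OC)c1 | intermediate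
10 | [(2S,3S)-2-[4-(TBS-oxy)-3-methoxyphenyl]-5-(4,7-dihydro-1,3-dioxepin-2-yl)-7-methoxy-2,3-dihydro-1-benzofuran-3-yl]methanol | OC[C@@H]1c2cc(C3OCC=CCO3)cc(OC)c2O[C@@H]1c1ccc(O[Si](C)(C)C(C)(C)C)c(OC)c1 | intermediate
11 | 2-(DBF)-4,7-dihydro-1,3-dioxepine (fragment A) | CC(C)(C)[Si](C)(C)OC[C@@H]1c2cc(C3OCC=CCO3)cc(OC)c2O[C@@H]1c1ccc(O[Si](C)(C)C(C)(C)C)c(OC)c1 | intermediate
12 | 4-bromo-2-methoxyphenol | COc1cc(Br)ccc1O | starting material
13 | 4-bromo-2-iodo-6-methoxyphenol | COc1cc(Br)cc(I)c1O | intermediate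
14 | (4-bromo-2-iodo-6-methoxyphenoxy)(tert-butyl)dimethylsilane | COc1cc(Br)cc(I)c1O[Si](C)(C)C(C)(C)C | intermediate
15 | (2-tert-butoxy-2-oxoethyl)zinc bromide | CC(C)(C)OC(=O)C[Zn]Br | starting material
16 | tert-butyl 2-[5-bromo-2-(TBS-oxy)-3-methoxyphenyl]acetate | COc1cc(Br)cc(CC(=O)OC(C)(C)C)c1O[Si](C)(C)C(C)(C)C | intermediate
17 | 2-[5-bromo-2-(TBS-oxy)-3-methoxyphenyl]acetic acid | COc1cc(Br)cc(CC(=O)O)c1O[Si](C)(C)C(C)(C)C | intermediate
18 | (R)-4-benzyl-1,3-oxazolidin-2-one | O=C1N[C@H](Cc2ccccc2)CO1 | starting material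
19 | 2-[5-bromo-2-(TBS-oxy)-3-methoxyphenyl]acetic pivalic anhydride | COc1cc(Br)cc(CC(=O)OC(=O)C(C)(C)C)c1O[Si](C)(C)C(C)(C)C | intermediate (not isolated)
20 | (R)-4-benzyl-3-{2-[5-bromo-2-(TBS-oxy)-3-methoxyphenyl]acetyl}-1,3-oxazolidin-2-one | COc1cc(Br)cc(CC(=O)N2C(=O)OC[C@H]2Cc2ccccc2)c1O[Si](C)(C)C(C)(C)C | intermediate
21 | trichlorotitanium (Z)-enolate of 20 | COc1cc(Br)cc(/C=C(\O[Ti](Cl)(Cl)Cl)N2C(=O)OC[C@H]2Cc2ccccc2)c1O[Si](C)(C)C(C)(C)C | intermediate (not isolated)
22 | (R)-4-benzyl-3-{(2S)-2-[5-bromo-2-(TBS-oxy)-3-methoxyphenyl]-3-hydroxypropanoyl}-1,3-oxazolidin-2-one | COc1cc(Br)cc([C@@H](CO)C(=O)N2C(=O)OC[C@H]2Cc2ccccc2)c1O[Si](C)(C)C(C)(C)C | intermediate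
23 | (2S)-2-[5-bromo-2-(TBS-oxy)-3-methoxyphenyl]-3-hydroxy-N-methoxy-N-methylpropanamide | COc1cc(Br)cc([C@@H](CO)C(=O)N(C)OC)c1O[Si](C)(C)C(C)(C)C | intermediate
24 | (2S)-2-[5-bromo-2-(TBS-oxy)-3-methoxyphenyl]-3-(TBS-oxy)-N-methoxy-N-methylpropanamide | COc1cc(Br)cc([C@@H](CO[Si](C)(C)C(C)(C)C)C(=O)N(C)OC)c1O[Si](C)(C)C(C)(C)C | intermediate
25 | tributyl(1-ethoxyvinyl)stannane | CCCC[Sn](CCCC)(CCCC)C(=C)OCC | starting material
26 | (2S)-2-[5-(1-ethoxyethenyl)-2-(TBS-oxy)-3-methoxyphenyl]-3-(TBS-oxy)-N-methoxy-N-methylpropanamide | CCOC(=C)c1cc(OC)c(O[Si](C)(C)C(C)(C)C)c(c1)[C@@H](CO[Si](C)(C)C(C)(C)C)C(=O)N(C)OC | intermediate (not isolated)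
27 | (2S)-2-[5-acetyl-2-(TBS-oxy)-3-methoxyphenyl]-3-(TBS-oxy)-N-methoxy-N-methylpropanamide | CC(=O)c1cc(OC)c(O[Si](C)(C)C(C)(C)C)c(c1)[C@@H](CO[Si](C)(C)C(C)(C)C)C(=O)N(C)OC | intermediate
28 | potassium enolate of 27 | [K+].[O-]C(=C)c1cc(OC)c(O[Si](C)(C)C(C)(C)C)c(c1)[C@@H](CO[Si](C)(C)C(C)(C)C)C(=O)N(C)OC | intermediate (not isolated)
29 | 1-(ArW)ethenyl trifluoromethanesulfonate (fragment B) | C=C(OS(=O)(=O)C(F)(F)F)c1cc(OC)c(O[Si](C)(C)C(C)(C)C)c(c1)[C@@H](CO[Si](C)(C)C(C)(C)C)C(=O)N(C)OC | intermediate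
30 | (5S)-2-(DBF)-5-[1-(ArW)ethenyl]-4,5-dihydro-1,3-dioxepine (acetal epimers) | C1(c2cc(OC)c3c(c2)[C@@H](CO[Si](C)(C)C(C)(C)C)[C@@H](c2ccc(O[Si](C)(C)C(C)(C)C)c(OC)c2)O3)OC[C@H](C(=C)c2cc(OC)c(O[Si](C)(C)C(C)(C)C)c(c2)[C@@H](CO[Si](C)(C)C(C)(C)C)C(=O)N(C)OC)C=CO1 | intermediate
31 | oxocarbenium ion / trifluoroborate enolate zwitterion from 30 | F[B-](F)(F)O/C=C\[C@@H](C(=C)c1cc(OC)c(O[Si](C)(C)C(C)(C)C)c(c1)[C@@H](CO[Si](C)(C)C(C)(C)C)C(=O)N(C)OC)C[O+]=Cc1cc(OC)c2c(c1)[C@@H](CO[Si](C)(C)C(C)(C)C)[C@@H](c1ccc(O[Si](C)(C)C(C)(C)C)c(OC)c1)O2 | intermediate (not isolated)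
32 | (2S,3R,4S)-2-(DBF)-4-[1-(ArW)ethenyl]oxolane-3-carbaldehyde (aryl cis to CHO; CHO trans to the C4 group) | [C@H]1(c2cc(OC)c3c(c2)[C@@H](CO[Si](C)(C)C(C)(C)C)[C@@H](c2ccc(O[Si](C)(C)C(C)(C)C)c(OC)c2)O3)OC[C@H](C(=C)c2cc(OC)c(O[Si](C)(C)C(C)(C)C)c(c2)[C@@H](CO[Si](C)(C)C(C)(C)C)C(=O)N(C)OC)[C@H]1C=O | intermediate
33 | (2S,3R,4R)-2-(DBF)-4-[1,2-dihydroxy-1-(ArW)ethyl]oxolane-3-carbaldehyde (tertiary carbinol epimers) | [C@H]1(c2cc(OC)c3c(c2)[C@@H](CO[Si](C)(C)C(C)(C)C)[C@@H](c2ccc(O[Si](C)(C)C(C)(C)C)c(OC)c2)O3)OC[C@H](C(O)(CO)c2cc(OC)c(O[Si](C)(C)C(C)(C)C)c(c2)[C@@H](CO[Si](C)(C)C(C)(C)C)C(=O)N(C)OC)[C@H]1C=O | intermediate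
34 | cis-fused bicyclic lactol: 4-(DBF)-1-(ArW)-1-(hydroxymethyl)tetrahydro-1H,3H-furo[3,4-c]furan-3-ol | [C@H]1(c2cc(OC)c3c(c2)[C@@H](CO[Si](C)(C)C(C)(C)C)[C@@H](c2ccc(O[Si](C)(C)C(C)(C)C)c(OC)c2)O3)OC[C@H]2[C@@H]1C(O)OC2(CO)c1cc(OC)c(O[Si](C)(C)C(C)(C)C)c(c1)[C@@H](CO[Si](C)(C)C(C)(C)C)C(=O)N(C)OC | intermediate (not isolated)
35 | (2S,3R,4R)-2-(DBF)-4-[1,2-dihydroxy-1-(ArW)ethyl]-3-(hydroxymethyl)oxolane | [C@H]1(c2cc(OC)c3c(c2)[C@@H](CO[Si](C)(C)C(C)(C)C)[C@@H](c2ccc(O[Si](C)(C)C(C)(C)C)c(OC)c2)O3)OC[C@H](C(O)(CO)c2cc(OC)c(O[Si](C)(C)C(C)(C)C)c(c2)[C@@H](CO[Si](C)(C)C(C)(C)C)C(=O)N(C)OC)[C@@H]1CO | intermediate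
36 | (2S,3R,4R)-2-(DBF)-3-(hydroxymethyl)-4-[(ArW)carbonyl]oxolane (open form of the hemiketal) | [C@H]1(c2cc(OC)c3c(c2)[C@@H](CO[Si](C)(C)C(C)(C)C)[C@@H](c2ccc(O[Si](C)(C)C(C)(C)C)c(OC)c2)O3)OC[C@H](C(=O)c2cc(OC)c(O[Si](C)(C)C(C)(C)C)c(c2)[C@@H](CO[Si](C)(C)C(C)(C)C)C(=O)N(C)OC)[C@@H]1CO | intermediate (not isolated)
37 | (2S,3R,4R)-2-(DBF)-4-[hydroxy(ArW)methyl]-3-(hydroxymethyl)oxolane (carbinol epimers) | [C@H]1(c2cc(OC)c3c(c2)[C@@H](CO[Si](C)(C)C(C)(C)C)[C@@H](c2ccc(O[Si](C)(C)C(C)(C)C)c(OC)c2)O3)OC[C@H](C(O)c2cc(OC)c(O[Si](C)(C)C(C)(C)C)c(c2)[C@@H](CO[Si](C)(C)C(C)(C)C)C(=O)N(C)OC)[C@@H]1CO | intermediate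
38 | (1S,3aR,4S,6aR)-1-(ArW)-4-(DBF)tetrahydro-1H,3H-furo[3,4-c]furan | [C@H]1(c2cc(OC)c3c(c2)[C@@H](CO[Si](C)(C)C(C)(C)C)[C@@H](c2ccc(O[Si](C)(C)C(C)(C)C)c(OC)c2)O3)OC[C@H]2[C@@H]1CO[C@@H]2c1cc(OC)c(O[Si](C)(C)C(C)(C)C)c(c1)[C@@H](CO[Si](C)(C)C(C)(C)C)C(=O)N(C)OC | intermediate
39 | (4-bromo-2-methoxyphenoxy)(tert-butyl)dimethylsilane | COc1cc(Br)ccc1O[Si](C)(C)C(C)(C)C | starting material
40 | [4-(TBS-oxy)-3-methoxyphenyl]lithium | [Li]c1ccc(O[Si](C)(C)C(C)(C)C)c(OC)c1 | intermediate (not isolated)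
41 | pentakis-TBS ether of the target: (2S)-3-(TBS-oxy)-1-[4-(TBS-oxy)-3-methoxyphenyl]-2-{2-(TBS-oxy)-3-methoxy-5-[(1S,3aR,4S,6aR)-4-(DBF)tetrahydro-1H,3H-furo[3,4-c]furan-1-yl]phenyl}propan-1-one | [C@H]1(c2cc(OC)c3c(c2)[C@@H](CO[Si](C)(C)C(C)(C)C)[C@@H](c2ccc(O[Si](C)(C)C(C)(C)C)c(OC)c2)O3)OC[C@H]2[C@@H]1CO[C@@H]2c1cc(OC)c(O[Si](C)(C)C(C)(C)C)c(c1)[C@@H](CO[Si](C)(C)C(C)(C)C)C(=O)c1ccc(O[Si](C)(C)C(C)(C)C)c(OC)c1 | intermediate
42 | CNP0174045.1 | COc1cc(C(=O)[C@H](CO)c2cc([C@H]3OC[C@H]4[C@@H]3CO[C@@H]4c3cc(OC)c4c(c3)[C@@H](CO)[C@@H](c3ccc(O)c(OC)c3)O4)cc(OC)c2O)ccc1O | target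

**Count**

Total steps: 25. Longest linear sequence: 18 steps (steps 8–17, then 18–25).

**Three steps most likely to fail**

1. Step 19 (ring contraction). The ion pair may collapse on the other face of the oxocarbenium carbon (aryl trans to formyl, all-trans product), which would give the wrong absolute configuration at the aryl-bearing ring carbon. The oxocarbenium may also be intercepted by the styrene double bond.

2. Step 18 (Heck union). Oxidative addition and insertion may be slow with two large partners used in near-equal amounts, the triflate may decompose under amine base at 60 °C, and the choice between the enantiotopic alkene carbons may erode. A minor C5 epimer would be a diastereomer and should be separable at 32.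
Fallback (oxidative boron-Heck, base-free at rt, in place of the triflate pathway): it sets out from 29 and 11 and comes back at 30. Miyaura borylation of 29 with B2pin2, PdCl2(PPh3)2, PPh3 and KOPh in toluene at 50 °C gives 2-[1-(ArW)ethenyl]-4,4,5,5-tetramethyl-1,3,2-dioxaborolane F1. F1 is coupled with 11 using Pd(OAc)2, a chiral pyridine-oxazoline ligand and benzoquinone in DMF at rt; insertion and beta-hydride elimination towards O–CH2 again give 30.

3. Step 24 (ketone formation). The aryllithium may deprotonate the benzylic carbon alpha to the amide in competition with addition, which would cause epimerisation of that centre and incomplete conversion.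
Fallback (aldehyde addition and neutral oxidation in place of direct acylation): it sets out from 38 and comes back at 41. DIBAL-H in THF at −78 °C reduces 38 to the aldehyde (2S)-3-(TBS-oxy)-2-{2-(TBS-oxy)-3-methoxy-5-[(1S,3aR,4S,6aR)-4-(DBF)tetrahydro-1H,3H-furo[3,4-c]furan-1-yl]phenyl}propanal F2, which is used at once. Addition of 40 to F2 at −78 °C gives the carbinol (2S)-3-(TBS-oxy)-1-[4-(TBS-oxy)-3-methoxyphenyl]-2-{2-(TBS-oxy)-3-methoxy-5-[(1S,3aR,4S,6aR)-4-(DBF)tetrahydro-1H,3H-furo[3,4-c]furan-1-yl]phenyl}propan-1-ol F3 as a mixture of carbinol epimers. Dess–Martin periodinane buffered with NaHCO3 then oxidises F3 to 41.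

**Further compounds**

F1 | step 18 | 2-[1-(ArW)ethenyl]-4,4,5,5-tetramethyl-1,3,2-dioxaborolane | C=C(B1OC(C)(C)C(C)(C)O1)c1cc(OC)c(O[Si](C)(C)C(C)(C)C)c(c1)[C@@H](CO[Si](C)(C)C(C)(C)C)C(=O)N(C)OC
F2 | step 24 | (2S)-3-(TBS-oxy)-2-{2-(TBS-oxy)-3-methoxy-5-[(1S,3aR,4S,6aR)-4-(DBF)tetrahydro-1H,3H-furo[3,4-c]furan-1-yl]phenyl}propanal | [C@H]1(c2cc(OC)c3c(c2)[C@@H](CO[Si](C)(C)C(C)(C)C)[C@@H](c2ccc(O[Si](C)(C)C(C)(C)C)c(OC)c2)O3)OC[C@H]2[C@@H]1CO[C@@H]2c1cc(OC)c(O[Si](C)(C)C(C)(C)C)c(c1)[C@@H](CO[Si](C)(C)C(C)(C)C)C=O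
F3 | step 24 | (2S)-3-(TBS-oxy)-1-[4-(TBS-oxy)-3-methoxyphenyl]-2-{2-(TBS-oxy)-3-methoxy-5-[(1S,3aR,4S,6aR)-4-(DBF)tetrahydro-1H,3H-furo[3,4-c]furan-1-yl]phenyl}propan-1-ol (carbinol epimers) | [C@H]1(c2cc(OC)c3c(c2)[C@@H](CO[Si](C)(C)C(C)(C)C)[C@@H](c2ccc(O[Si](C)(C)C(C)(C)C)c(OC)c2)O3)OC[C@H]2[C@@H]1CO[C@@H]2c1cc(OC)c(O[Si](C)(C)C(C)(C)C)c(c1)[C@@H](CO[Si](C)(C)C(C)(C)C)C(O)c1ccc(O[Si](C)(C)C(C)(C)C)c(OC)c1
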